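The runs are simulated for an exercise; noise was put on by code.

The constants of this flask are not given, so they have to be read from two runs in which gas, held at saturation, passes into solution as reagent and turns substrate into target.

| setting | Saturday's | Wednesday's | flask |
|---|---|---|---|
| substrate | 20 mM | 10 mM | 20 mM |
| gas | 2.6 mM (held) | 2.6 mM (held) | 2.6 mM (held) |
| remark | the very flask that is asked about, followed so far | run made earlier |  |
| time |  |  | 2.5 h |

| run | time / min | target / % | substrate / % |
|---|---|---|---|
| Saturday's | 1.33 | 1 | 101 |
| Saturday's | 2.50 | 0 | 98 |
| Saturday's | 4.00 | 0 | 102 |
| Saturday's | 6.00 | 1 | 101 |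
| Saturday's | 10.0 | 1 | 98 |
| Saturday's | 20.0 | 3 | 96 |
| Wednesday's | 8.00 | 0 | 100 |
| Wednesday's | 20.0 | 0 | 98 |
| Wednesday's | 40.0 | 4 | 98 |
| Wednesday's | 60.0 | 10 | 94 |
| Wednesday's | 80.0 | 11 | 90 |
| Wednesday's | 120 | 16 | 83 |

(scatter of a reading: 2 percentage points)

- the analysis behind the earlier runs scatters by 2 percentage points, standard deviation
- at the start none of the gas is in solution
- reagent is what gas becomes in solution

- the target standing at 2.5 h, as a percentage of the substrate charged
- concentration of reagent in solution at 2.5 h, in percent of saturation

What do the runs give first? Wednesday's last reading, 16 % of target after 120 min, read as an average over that run, is a fractional rate of 0.00133 min⁻¹.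

Does that hold at twice the charge? While reagent stands steady, the reaction is pseudo-first-order in substrate, so percentages should run alike. The rate gives 2.66 % at 20.0 min, and Saturday's run reads 3 %. For the asked time I say 20.0 %.

But does reagent stand steady? Take the reagent's turnover time, the time the reaction in this flask needs to use one saturation's worth of reagent, 2.6 mM: 97.5 min. If reagent is steady, its share of saturation is that time over the sum of that time and the uptake time, the time gas needs to refill the solution.

And the uptake time? Wednesday's reading at 20.0 min lies 2.7 percentage points under the line, with a scatter of 2 points, so I see no firm lag and allow about 10.0 min. That guess is shorter than the turnover time, so my estimate is reagent at about 90.7 % of saturation.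

The forecast says 19 % of target (15 % to 25 %) and reagent at 84 % of saturation (72 % to 93 %), holding that “The lag suggests slow gas uptake”. My reagent figure stands higher.

The flask gives 19.9 % of target, with reagent at 95.9 % of saturation.

    substrate + reagent ⇌ target + released group (K = 1.26, k = 0.705 L mol⁻¹ min⁻¹)
    gas ⇌ reagent, rate k2*(csat - [reagent]) (kL = 0.187 min⁻¹)
    2 substrate → self-condensation product (k = 7.89 × 10⁻⁵ L mol⁻¹ min⁻¹)

The uptake time of the gas, the inverse of its coefficient, is 5.35 min, shorter than the turnover time of 97.5 min reckoned from Wednesday's average rate, which puts the share at 94.8 %, and this flask holds 2.49 mM of reagent at 2.50 h. In the neighbouring flask with 12 mM of substrate, the same fractional rate makes the turnover time 162 min, the two times give 96.8 %, and reagent there stands at 97.2 % of saturation at 2.50 h.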